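**Retrosynthetic overview** (labdane numbering C1–C20)

1. Target ⇒ acyclic isomer (only ring: the butenolide; only carbinol stereocentre: C6). One cobalt-hydride MHAT radical cycloisomerization forms C4–C5 (ring A, first), then C9–C10 (ring B, second), and ends by leaving the C7=C8 bond.
2. Acyclic ester ⇒ Still–Gennari Z-olefination (C8=C9) of an α-branched phosphonate with 3-(2-oxo-2,5-dihydrofuran-3-yl)propanal.
3. Phosphonate ⇒ C7–C8 alkylation with the (R)-chlorohydrin already esterified with (R)-2-methylbutanoic acid; C6 comes from CBS reduction of a chloromethyl enone.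
4. Enone ⇒ zirconium-catalysed carboalumination of 6-methylhept-6-en-1-yne (E-C5=C10 and the C10 methyl) plus chloroacetyl chloride; enyne ⇒ acetylide alkylation.
5. Aldehyde ⇒ Negishi coupling of 3-bromofuran-2(5H)-one with acetal-protected 3-oxopropylzinc bromide, then hydrolysis.

Assumption: 5-bromo-2-methylpent-1-ene, (R)-2-methylbutanoic acid, 3-bromofuran-2(5H)-one and [2-(1,3-dioxolan-2-yl)ethyl]zinc bromide (THF solution) are taken as catalogue chemicals.

**Route**

Step 1
Reactants: 1 5-bromo-2-methylpent-1-ene; 2 lithium acetylide–ethylenediamine complex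
Product: 3 6-methylhept-6-en-1-yne
Conditions: 2 (1.3 equiv), DMSO, 10 °C → rt
Reagents that add atoms: none
Why: SN2 alkylation of lithium acetylide at the unhindered primary bromide in DMSO gives the terminal alkyne without touching the 1,1-disubstituted alkene, and no stereocentre is formed.

Step 2
Reactants: 3 6-methylhept-6-en-1-yne; 4 chloroacetyl chloride
Product: 6 (3E)-1-chloro-4,8-dimethylnona-3,8-dien-2-one, via E-alkenyldimethylalane 5 (not isolated)
Conditions: AlMe3 (2.0 equiv), Zr(C5H5)2Cl2 (0.25 equiv), CH2Cl2, 0 °C → rt, 12 h; volatiles removed in vacuo; then 4 (1.5 equiv), CH2Cl2, –30 → 0 °C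
Reagents that add atoms: trimethylaluminium, C[Al](C)C
Why: Zirconium-catalysed Negishi carboalumination adds CH3 and Al syn across the terminal alkyne with CH3 on the internal carbon, which fixes the E geometry of the future C5=C10 bond, and the alkenyl–aluminium bond is then acylated with retention by the acid chloride (alkenylalane acylation).

Step 3
Reactants: 6 (3E)-1-chloro-4,8-dimethylnona-3,8-dien-2-one
Product: 7 (2R,3E)-1-chloro-4,8-dimethylnona-3,8-dien-2-ol
Conditions: (R)-1-methyl-3,3-diphenyltetrahydro-1H,3H-pyrrolo[1,2-c][1,3,2]oxazaborole [(R)-Me-CBS] (0.15 equiv), catecholborane (1.5 equiv), toluene, –78 °C; MeOH, then aq NaHCO3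
Reagents that add atoms: none
Why: Corey–Bakshi–Shibata reduction with catecholborane (which does not hydroborate the alkenes at –78 °C) reduces the enone in the 1,2-sense with the alkenyl group as the large substituent, so the (R)-catalyst gives the (R)-chlorohydrin whose carbinol carbon becomes C6.

Step 4
Reactants: 7 (2R,3E)-1-chloro-4,8-dimethylnona-3,8-dien-2-ol; 8 (2R)-2-methylbutanoic acid
Product: 9 (2R,3E)-1-chloro-4,8-dimethylnona-3,8-dien-2-yl (2R)-2-methylbutanoate
Conditions: 8 (1.3 equiv), DCC (1.4 equiv), 4-(dimethylamino)pyridine (0.1 equiv), CH2Cl2, 0 °C → rt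
Reagents that add atoms: none
Why: Steglich esterification acylates the secondary allylic alcohol under near-neutral conditions that neither close the chlorohydrin to an epoxide nor epimerise the α-centre of the acid, whose (R) configuration is bought.

Step 5
Reactants: 9 (2R,3E)-1-chloro-4,8-dimethylnona-3,8-dien-2-yl (2R)-2-methylbutanoate
Product: 10 methyl (4S,5E)-2-[bis(2,2,2-trifluoroethoxy)phosphoryl]-6,10-dimethyl-4-{[(2R)-2-methylbutanoyl]oxy}undeca-5,10-dienoate (both C2 epimers)
Conditions: methyl bis(2,2,2-trifluoroethyl)phosphonoacetate (2.0 equiv), NaH (1.9 equiv), Bu4NI (0.2 equiv), DMF, 0 → 60 °C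
Reagents that add atoms: methyl 2-[bis(2,2,2-trifluoroethoxy)phosphoryl]acetate, COC(=O)CP(=O)(OCC(F)(F)F)OCC(F)(F)F
Why: Malonate-type SN2 alkylation of the soft sodium phosphonoacetate anion at the primary carbon, assisted by iodide (Finkelstein exchange), forms the C7–C8 bond without touching C6, and the new phosphonate carbon is an epimer mixture that is erased in step 8.

Step 6
Reactants: 11 3-bromofuran-2(5H)-one; 12 [2-(1,3-dioxolan-2-yl)ethyl]zinc bromide (3-oxopropylzinc bromide protected as its ethylene acetal)
Product: 13 3-[2-(1,3-dioxolan-2-yl)ethyl]furan-2(5H)-one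
Conditions: 12 (1.3 equiv), Pd(PPh3)4 (5 mol%), THF, 45 °C
Reagents that add atoms: none
Why: Negishi sp2–sp3 cross-coupling works because zerovalent palladium inserts readily into the activated C–Br bond of the α-bromobutenolide and the functionalised alkylzinc transmetallates without attacking the lactone.

Step 7
Reactants: 13 3-[2-(1,3-dioxolan-2-yl)ethyl]furan-2(5H)-one
Product: 14 3-(2-oxo-2,5-dihydrofuran-3-yl)propanal
Conditions: 1 M aq HCl, THF, rt
Reagents that add atoms: water, O
Why: Acid-catalysed acetal hydrolysis releases the aldehyde while the butenolide is stable to dilute aqueous acid.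

Step 8
Reactants: 10 methyl (4S,5E)-2-[bis(2,2,2-trifluoroethoxy)phosphoryl]-6,10-dimethyl-4-{[(2R)-2-methylbutanoyl]oxy}undeca-5,10-dienoate; 14 3-(2-oxo-2,5-dihydrofuran-3-yl)propanal
Product: 16 methyl (2Z,4S,5E)-6,10-dimethyl-4-{[(2R)-2-methylbutanoyl]oxy}-2-[3-(2-oxo-2,5-dihydrofuran-3-yl)propylidene]undeca-5,10-dienoate, via potassium phosphonoenolate 15 (not isolated)
Conditions: KN(SiMe3)2 (1.0 equiv), 18-crown-6 (3 equiv), THF, –78 °C, 30 min; then 14 (1.2 equiv), –78 °C
Reagents that add atoms: none
Why: Still–Gennari olefination gives the Z-enoate (ester cis to the C11 chain, C7 trans to C11) because the electron-poor bis(trifluoroethyl) phosphonate eliminates kinetically from the syn adduct under dissociating potassium/crown-ether conditions at –78 °C, where the stabilised anion leaves the esters and the butenolide alone.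

Step 9
Reactants: 16 methyl (2Z,4S,5E)-6,10-dimethyl-4-{[(2R)-2-methylbutanoyl]oxy}-2-[3-(2-oxo-2,5-dihydrofuran-3-yl)propylidene]undeca-5,10-dienoate
Product: 17 methyl (5S,6S,9R,10R)-6-{[(2R)-2-methylbutanoyl]oxy}-16-oxo-15,16-epoxylabda-7,13-dien-17-oate (CNP0147155.1)
Conditions: Co(C36H52N2O2)Cl [chloride of the trivalent cobalt complex of N,N′-bis(3,5-di-tert-butylsalicylidene)cyclohexane-1,2-diamine] (10 mol%), PhSiH3 (20 mol%), degassed benzene (0.01 M), 22 °C
Reagents that add atoms: none
Why: Proposed new method: a trivalent cobalt hydride formed from the cobalt chloride and PhSiH3 transfers a hydrogen atom to the 1,1-disubstituted alkene (MHAT), the tertiary C4 radical closes ring A by 6-endo attack on C5, the tertiary C10 radical closes ring B by 6-endo attack on the β-carbon C9 of the enoate, and the α-ester radical at C8 returns H7 to divalent cobalt to leave the C7=C8 bond and regenerate the hydride, the closest known reaction types being cobalt–salen MHAT cycloisomerization of dienes and MHAT-initiated radical polyene bicyclization onto unsaturated esters; in the chair–chair transition state the C6 acyloxy group is equatorial (its C–H eclipses the C5=C10 plane to avoid allylic 1,3-strain with the C10 methyl), the E-alkene gives the trans ring fusion and the Z-enoate places C11 equatorial, so C5 (S), C10 (R) and C9 (R) are all set from the C6 (S) centre.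

**Compound list**

1 | 5-bromo-2-methylpent-1-ene | C=C(C)CCCBr | starting material
2 | lithium acetylide–ethylenediamine complex | [Li]C#C.NCCN | starting material
3 | 6-methylhept-6-en-1-yne | C=C(C)CCCC#C | intermediate
4 | chloroacetyl chloride | ClCC(Cl)=O | starting material
5 | dimethyl[(1E)-2,6-dimethylhepta-1,6-dien-1-yl]alumane | C=C(C)CCC/C(C)=C/[Al](C)C | intermediate
6 | (3E)-1-chloro-4,8-dimethylnona-3,8-dien-2-one | C=C(C)CCC/C(C)=C/C(=O)CCl | intermediate
7 | (2R,3E)-1-chloro-4,8-dimethylnona-3,8-dien-2-ol | O[C@H](/C=C(\C)CCCC(C)=C)CCl | intermediate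
8 | (2R)-2-methylbutanoic acid | CC[C@@H](C)C(=O)O | starting material
9 | (2R,3E)-1-chloro-4,8-dimethylnona-3,8-dien-2-yl (2R)-2-methylbutanoate | CC[C@@H](C)C(=O)O[C@H](/C=C(\C)CCCC(C)=C)CCl | intermediate
10 | methyl (4S,5E)-2-[bis(2,2,2-trifluoroethoxy)phosphoryl]-6,10-dimethyl-4-{[(2R)-2-methylbutanoyl]oxy}undeca-5,10-dienoate | CC[C@@H](C)C(=O)O[C@H](/C=C(\C)CCCC(C)=C)CC(C(=O)OC)P(=O)(OCC(F)(F)F)OCC(F)(F)F | intermediate
11 | 3-bromofuran-2(5H)-one | O=C1OCC=C1Br | starting material
12 | [2-(1,3-dioxolan-2-yl)ethyl]zinc bromide | Br[Zn]CCC1OCCO1 | starting material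
13 | 3-[2-(1,3-dioxolan-2-yl)ethyl]furan-2(5H)-one | O=C1OCC=C1CCC1OCCO1 | intermediate
14 | 3-(2-oxo-2,5-dihydrofuran-3-yl)propanal | O=CCCC1=CCOC1=O | intermediate
15 | potassium salt of the C2 carbanion of 10 | CC[C@@H](C)C(=O)O[C@H](/C=C(\C)CCCC(C)=C)C[C-](C(=O)OC)P(=O)(OCC(F)(F)F)OCC(F)(F)F.[K+] | intermediate
16 | methyl (2Z,4S,5E)-6,10-dimethyl-4-{[(2R)-2-methylbutanoyl]oxy}-2-[3-(2-oxo-2,5-dihydrofuran-3-yl)propylidene]undeca-5,10-dienoate | CC[C@@H](C)C(=O)O[C@H](/C=C(\C)CCCC(C)=C)C/C(C(=O)OC)=C/CCC1=CCOC1=O | intermediate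
17 | methyl (5S,6S,9R,10R)-6-{[(2R)-2-methylbutanoyl]oxy}-16-oxo-15,16-epoxylabda-7,13-dien-17-oate (6α-acyloxy, 5α-H, 9α-H, 10β-CH3) | CC[C@@H](C)C(=O)O[C@H]1C=C(C(=O)OC)[C@H](CCC2=CCOC2=O)[C@@]2(C)CCCC(C)(C)[C@H]12 | target

**Totals and risks**

Total step count: 9. Longest linear sequence: 7 (steps 1, 2, 3, 4, 5, 8, 9).

Step 9 is the most likely to fail.
- The C8 radical may return the hydrogen from C9 instead of C7 (giving the 8(9)-ene) or be reduced.
- The C10 radical may be quenched before ring B closes.
- The terminal alkene may simply isomerise.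
- The 1,2-induction from C6 in the first ring closure is predicted from sterics, not demonstrated.

Fallback for step 9: it sets out from 16 and comes back at 17. The bicyclization is run as a hydrochlorination with the salen complex of divalent cobalt Co(C36H52N2O2) (8 mol%), 4-methylbenzenesulfonyl chloride (added slowly), PhSiH3 and EtOH at rt. The C8 radical is then ended by chlorine-atom transfer instead of hydrogen return, giving the tertiary 8-chloro ester F1. Dehydrochlorination of F1 with DBU in toluene at 60 °C removes the accessible H7 and gives 17. The position of the double bond is thereby decided in a separate polar elimination.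

Step 5 is the second risk: the β-acyloxy primary chloride is a sluggish electrophile, and the phosphonate anion may attack the ester instead.

Fallback for step 5: it sets out from 6 and comes back at 10. The sodium phosphonoacetate is alkylated with the far more reactive α-chloro ketone 6 (DMF, 0 °C) to the keto phosphonate F2. The enone carbonyl is reduced with (R)-Me-CBS and catecholborane at –78 °C to the hydroxy phosphonate F3. F3 is acylated at once with 8 (DCC, 4-(dimethylamino)pyridine), before it can lactonise, to give 10.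

Step 2 is the third risk: methyl transfer from aluminium or Lewis-acid acylation of the 1,1-disubstituted alkene may compete with acylation of the alkenyl–aluminium bond.

Fallback for step 2: it sets out from 3 and comes back at 6. After the same carboalumination, alane 5 is quenched with I2 to the isolable alkenyl iodide F4. Halogen–lithium exchange (t-BuLi, Et2O, –78 °C) gives the alkenyllithium F5. F5 is acylated with 2-chloro-N-methoxy-N-methylacetamide to give 6 without any Lewis acid.

**Further compounds**

F1 | step 9 | methyl (5S,6S,9R,10S)-8-chloro-6-{[(2R)-2-methylbutanoyl]oxy}-16-oxo-15,16-epoxylabd-13-en-17-oate (C8 epimers) | CC[C@@H](C)C(=O)O[C@H]1CC(Cl)(C(=O)OC)[C@H](CCC2=CCOC2=O)[C@@]2(C)CCCC(C)(C)[C@H]12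
F2 | step 5 | methyl (5E)-2-[bis(2,2,2-trifluoroethoxy)phosphoryl]-6,10-dimethyl-4-oxoundeca-5,10-dienoate | C=C(C)CCC/C(C)=C/C(=O)CC(C(=O)OC)P(=O)(OCC(F)(F)F)OCC(F)(F)F
F3 | step 5 | methyl (4S,5E)-2-[bis(2,2,2-trifluoroethoxy)phosphoryl]-4-hydroxy-6,10-dimethylundeca-5,10-dienoate | O[C@H](/C=C(\C)CCCC(C)=C)CC(C(=O)OC)P(=O)(OCC(F)(F)F)OCC(F)(F)F
F4 | step 2 | (1E)-1-iodo-2,6-dimethylhepta-1,6-diene | C=C(C)CCC/C(C)=C/I
F5 | step 2 | [(1E)-2,6-dimethylhepta-1,6-dien-1-yl]lithium | C=C(C)CCC/C(C)=C/[Li]
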